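The earlier runs and the new flask are simulated from invented constants; the scatter is artificial.

The trap in the dusk run is the straight line: it looks like a rate that lasts to the end.

the same everywhere: solid substrate 0.20 M; initiator 2.5 mol%
- dusk: reagent 1.5 equiv; scavenger 1.4 equiv; run made earlier
- ash: reagent 1.50 equiv; scavenger 1.20 equiv; time 3.0 d
- elm: reagent 1.50 equiv; scavenger 1.60 equiv; time 3.0 d
- maple: reagent 1.50 equiv; scavenger 2.00 equiv; time 3.0 d

dusk run (percent of the solid substrate charged)

| time / h | solid substrate / % | product / % |
|---|---|---|
| 8.00 | 76.2 | 3.6 |
| 15.0 | 61.6 | 14.9 |
| 20.0 | 55.3 | 24.0 |
| 30.0 | 41.9 | 36.5 |
| 40.0 | 28.4 | 47.8 |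

(each reading ± 1 percentage point)

- part of the solid substrate that has reacted (what has only dissolved counts as not reacted) at the end, ash
- part of the solid substrate that has reacted (what has only dissolved counts as not reacted) at the end, elm
- part of the solid substrate that has reacted (what has only dissolved counts as not reacted) at the end, maple
- what raising the equivalents of scavenger from its lowest to its highest value here does to the part of the solid substrate that has reacted (what has only dissolved counts as not reacted) (changes below 5 percentage points count as none) (it rises / no change / it falls)

- as a solid, counted per litre of solution: solid substrate
- at the start none of the solid substrate is in solution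
- what has only dissolved of solid substrate counts as not reacted
- no earlier run changes the charge of scavenger; that part of a forecast is a guess

1. First rung: I call what is neither solid nor product the solution stock. It reads 20.2% at 8.00 h and 23.8% at 40.0 h, so it fills early and then holds a quasi-steady state, averaging 22.0% over the readings.

2. Next rung: product climbs steadily from 15.0 h to 40.0 h. Dividing the stock by that climb gives a stock lifetime of 16.7 h.

3. Slower rung: I extend the solid's fall over the same readings to zero and get 61.4 h. This is my run-out time, the hour at which the straight fall of the solid reaches zero. It comes later than the stock lifetime, so on this reckoning the stock is replaced 3.68 times before then.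

4. Last rung: the asked time 3.0 d comes later than the run-out time, so on my reckoning control passes from the dissolving solid to the decay of the stock for the last 10.6 h. If the stock lifetime holds, I reckon 88.4% reacted. No run varies the scavenger, so using this number for each flask is a guess.

5. The forecast gives 88% for ash, 88% for elm and 87% for maple, with the trend no change: “The solid should run out at about 60 h.”

6. The flasks give 82.3% for ash, 82.3% for elm and 82.3% for maple, a change of −0.011 percentage points, so the trend is no change. Ash stands 6.1 points below my reckoning.

    starting material + released group ⇌ idle adduct, settled at all times (K = 6.10 L mol⁻¹)
    initiator → 2 initiating radical (k = 0.0180 h⁻¹)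
    scavenger + released group → scavenged by-product (k = 34.0 L mol⁻¹ h⁻¹)
    starting material + second chain carrier → released group + first chain carrier (k = 8.90 × 10⁶ L mol⁻¹ h⁻¹)
    starting material + initiating radical → capped initiator + first chain carrier (k = 63000 L mol⁻¹ s⁻¹)
    2 second chain carrier → ended chains (k = 4.00 × 10⁸ L mol⁻¹ s⁻¹)
    solid substrate ⇌ starting material, rate k7*(cs7 - [starting material]) while solid is left; crystals form when [starting material] > cs7 (solubility = 0.0660 M, k = 0.140 h⁻¹)
    reagent + first chain carrier → product + second chain carrier (k = 12000 L mol⁻¹ s⁻¹)

In maple, solid substrate crawls into solution, with half the dissolving up to the asked time done by 0.970 d, while the initiator, with a half-life of 1.6 d by its own decay, falls to 27% of its charge at 3.0 d. The 10.6 h past my run-out time end with solid substrate at 0% and starting material at 17.7%, and the same flask read at 12 d, 4.69 run-out times, holds 0.300% starting material.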